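**Strategy.** Ring A (C1–C5, C10; eudesmane numbering) is treated as a [4+2] adduct. The diene is C3=C4–C5=C10, a 2-ethoxydiene whose C5=C10 edge lies in ring B made from (R)-carvone; the dienophile is a chiral N-acryloyl oxazolidinone that stands for ethylene. One auxiliary-controlled, Lewis-acid-promoted Diels–Alder reaction joins C10 to C1 and C3 to C2, closes ring A and sets the quaternary C10. The acyl group on C1 is then removed by decarboxylation; the C4 oxygen, unmasked as a ketone, gives the C3=C4 double bond and the C15 hydroxymethyl through an enol triflate. The (Z)-coumarate and the acrylic acid are installed last.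

Key step: step 4

Remark: eudesmane numbering is used for all bicyclic compounds (ring A = C1–C5, C10; ring B = C5–C10; C11–C13 on C7; C14 = methyl on C10; C15 on C4; β = face of the C10 methyl); the stannanes, [bis(2,2,2-trifluoroethoxy)phosphoryl]acetic acid and 18 are taken as commercial.

Step 1
Reactants: 1 (R)-(−)-carvone
Product: 3 (5R)-2-methyl-5-(prop-1-en-2-yl)cyclohex-1-en-1-yl trifluoromethanesulfonate, via lithium enolate 2 (not isolated)
Conditions: L-Selectride, THF, −78 °C; then PhNTf2, −78 °C → rt; aq. NH4Cl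
Reagents that add atoms: N-phenylbis(trifluoromethanesulfonimide), O=S(=O)(N(c1ccccc1)S(=O)(=O)C(F)(F)F)C(F)(F)F
Why: Conjugate hydride reduction gives the C5–C10 enolate regiospecifically and O-triflation (enolate trapping) fixes the tetrasubstituted C5=C10 double bond, while the carvone stereocentre (future C7) is not touched.

Step 2
Reactants: 3 (5R)-2-methyl-5-(prop-1-en-2-yl)cyclohex-1-en-1-yl trifluoromethanesulfonate
Product: 4 (4R)-2-(1-ethoxyethenyl)-1-methyl-4-(prop-1-en-2-yl)cyclohex-1-ene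
Conditions: tributyl(1-ethoxyvinyl)stannane, Pd(PPh3)4 (5 mol %), LiCl, THF, reflux; aq. KF, basic alumina
Reagents that add atoms: tributyl(1-ethoxyvinyl)stannane, CCCC[Sn](CCCC)(CCCC)C(=C)OCC
Why: Stille coupling of the vinyl triflate attaches C4 (with its oxygen) and C3 to C5 and should give the 2-ethoxy-1,3-diene C3=C4–C5=C10, which is kept away from acid.

Step 3
Reactants: 5 (R)-4-benzyl-1,3-oxazolidin-2-one
Product: 7 (R)-3-acryloyl-4-benzyl-1,3-oxazolidin-2-one, via lithium oxazolidinide 6 (not isolated)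
Conditions: n-BuLi, THF, −78 °C; then acryloyl chloride, −78 → 0 °C
Reagents that add atoms: acryloyl chloride, C=CC(=O)Cl
Why: N-acylation of the lithiated oxazolidinone gives the chiral acrylimide dienophile.

Step 4
Reactants: 4 (4R)-2-(1-ethoxyethenyl)-1-methyl-4-(prop-1-en-2-yl)cyclohex-1-ene; 7 (R)-3-acryloyl-4-benzyl-1,3-oxazolidin-2-one
Product: 8 (R)-4-benzyl-3-[(4-ethoxy-15-noreudesma-4,11-dien-1α-yl)carbonyl]-1,3-oxazolidin-2-one (7β-isopropenyl; 10β-methyl; acyl group on C1 α)
Conditions: Et2AlCl (1.5 equiv), CH2Cl2, −78 → −40 °C; Et3N, then aq. NaHCO3/Rochelle salt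
Reagents that add atoms: none
Why: The aluminium chelate of s-cis acrylimide 7 should react with the 2-ethoxydiene in a strongly asynchronous [4+2] cycloaddition in which the enol-ether terminus C3 bonds to the β-carbon of the acrylimide (C2) and C10 to its α-carbon (C1); the closest known reaction type is the auxiliary-controlled, Lewis-acid-promoted Diels–Alder reaction of N-acryloyl oxazolidinones. Ring A closes by this suprafacial [4+2] addition (in the stepwise limit a Mukaiyama–Michael addition followed by 6-endo closure of the aluminium enolate on the oxocarbenium ion), and the 2-ethoxy donor fixes the "para" regiochemistry. The new stereocentres C10 (quaternary) and C1 are under reagent control: the benzyl group of the (R)-auxiliary shields one face of the chelated dienophile so that its Cα-Re face reacts, and the endo transition state then places the dienophile on the α face of the diene. C1 therefore enters anti to the C7 isopropenyl group and the C10 methyl ends β. The step needs this facial selectivity against the weak intrinsic bias of the remote C7 centre, which by analogy with dihydrocarvone enolate alkylations would lead to the 10-epi series; this is why reagent control is used, and C5 is not yet a stereocentre.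

Step 5
Reactants: 8 (R)-4-benzyl-3-[(4-ethoxy-15-noreudesma-4,11-dien-1α-yl)carbonyl]-1,3-oxazolidin-2-one
Product: 11 4-oxo-15-nor-5α-eudesm-11-ene-1α-carboxylic acid, via lithium peroxycarboxylate 9 (not isolated), via lithium carboxylate 10 (not isolated)
Conditions: LiOH, H2O2, THF–H2O, 0 °C; Na2SO3; then 1 M HCl, THF, 0 °C → rt
Reagents that add atoms: hydrogen peroxide, OO; water, O
Why: Hydroperoxide cleaves the exocyclic imide carbonyl and releases the auxiliary, and the acidic work-up hydrolyses the enol ether with kinetic protonation of C5 on the α face, anti to the axial C10 methyl, which should give the trans ring fusion (5α-H).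

Step 6
Reactants: 11 4-oxo-15-nor-5α-eudesm-11-ene-1α-carboxylic acid
Product: 13 15-nor-5α-eudesm-11-en-4-one, via Barton ester 12 (not isolated)
Conditions: N-hydroxypyridine-2-thione, DCC, DMAP (cat.), CH2Cl2, rt, dark; then t-BuSH, hν (W lamp), rt
Reagents that add atoms: none
Why: Barton reductive decarboxylation turns C1 into CH2 through the C1 radical, which takes hydrogen from the thiol, and no remaining stereocentre is involved.

Step 7
Reactants: 13 15-nor-5α-eudesm-11-en-4-one
Product: 15 15-nor-5α-eudesma-3,11-dien-4-yl trifluoromethanesulfonate, via potassium enolate 14 (not isolated)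
Conditions: KHMDS, THF, −78 °C; then PhNTf2, −78 → 0 °C; aq. NH4Cl
Reagents that add atoms: N-phenylbis(trifluoromethanesulfonimide), O=S(=O)(N(c1ccccc1)S(=O)(=O)C(F)(F)F)C(F)(F)F
Why: Kinetic deprotonation at the C3 methylene rather than the hindered C5 methine, then O-triflation, should place the double bond at C3=C4 and leave the C5 configuration intact (kinetic enol triflate formation).

Step 8
Reactants: 15 15-nor-5α-eudesma-3,11-dien-4-yl trifluoromethanesulfonate
Product: 16 5α-eudesma-3,11-dien-15-ol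
Conditions: (tributylstannyl)methanol, Pd(PPh3)4 (10 mol %), LiCl, dioxane, 100 °C
Reagents that add atoms: (tributylstannyl)methanol, CCCC[Sn](CCCC)(CCCC)CO
Why: Stille hydroxymethylation of the vinyl triflate installs C15 as CH2OH on C4 with the C3=C4 position fixed by the triflate.

Step 9
Reactants: 16 5α-eudesma-3,11-dien-15-ol
Product: 17 5α-eudesma-3,11-dien-15-yl [bis(2,2,2-trifluoroethoxy)phosphoryl]acetate
Conditions: [bis(2,2,2-trifluoroethoxy)phosphoryl]acetic acid, DCC, DMAP (cat.), CH2Cl2, 0 °C → rt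
Reagents that add atoms: [bis(2,2,2-trifluoroethoxy)phosphoryl]acetic acid, OC(=O)CP(=O)(OCC(F)(F)F)OCC(F)(F)F
Why: Steglich esterification of the primary allylic alcohol attaches the phosphonoacetate needed for the Z-selective olefination.

Step 10
Reactants: 17 5α-eudesma-3,11-dien-15-yl [bis(2,2,2-trifluoroethoxy)phosphoryl]acetate; 18 4-[(tert-butyldimethylsilyl)oxy]benzaldehyde
Product: 20 5α-eudesma-3,11-dien-15-yl (Z)-3-[4-(tert-butyldimethylsilyloxy)phenyl]prop-2-enoate, via phosphonate anion 19 (not isolated)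
Conditions: KHMDS, 18-crown-6, THF, −78 °C; then 18, −78 °C
Reagents that add atoms: none
Why: Still–Gennari olefination, in which the electron-poor phosphonate eliminates quickly from the kinetic adduct, should give the (Z)-cinnamate.

Step 11
Reactants: 20 5α-eudesma-3,11-dien-15-yl (Z)-3-[4-(tert-butyldimethylsilyloxy)phenyl]prop-2-enoate
Product: 21 12-hydroxy-5α-eudesma-3,11(13)-dien-15-yl (Z)-3-[4-(tert-butyldimethylsilyloxy)phenyl]prop-2-enoate
Conditions: SeO2 (0.5 equiv), t-BuOOH (3 equiv), salicylic acid (cat.), CH2Cl2, rt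
Reagents that add atoms: tert-butyl hydroperoxide, CC(C)(C)OO (oxygen delivered through catalytic selenium dioxide, O=[Se]=O)
Why: The selenium dioxide ene reaction/[2,3]-shift should occur at the electron-rich 1,1-disubstituted isopropenyl group, because the C3=C4 bond is deactivated by its allylic acyloxy group and the cinnamate double bond is electron-poor.

Step 12
Reactants: 21 12-hydroxy-5α-eudesma-3,11(13)-dien-15-yl (Z)-3-[4-(tert-butyldimethylsilyloxy)phenyl]prop-2-enoate
Product: 23 15-[(Z)-3-(4-(tert-butyldimethylsilyloxy)phenyl)prop-2-enoyloxy]-5α-eudesma-3,11(13)-dien-12-oic acid, via enal 22 (not isolated)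
Conditions: TEMPO (cat.), PhI(OAc)2, CH2Cl2, rt; then NaClO2, NaH2PO4, 2-methyl-2-butene, t-BuOH–H2O, rt
Reagents that add atoms: sodium chlorite, [Na+].[O-]Cl=O
Why: Oxoammonium oxidation of the allylic alcohol followed by Pinnick oxidation of the enal gives the α-methylene acid under conditions that leave the alkenes, the ester and the silyl ether alone.

Step 13
Reactants: 23 15-[(Z)-3-(4-(tert-butyldimethylsilyloxy)phenyl)prop-2-enoyloxy]-5α-eudesma-3,11(13)-dien-12-oic acid
Product: 24 2-[(2R,4aR,8aR)-8-({[(2Z)-3-(4-hydroxyphenyl)prop-2-enoyl]oxy}methyl)-4a-methyl-1,2,3,4,4a,5,6,8a-octahydronaphthalen-2-yl]prop-2-enoic acid (target)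
Conditions: TBAF, AcOH, THF, 0 °C
Reagents that add atoms: none
Why: Buffered fluoride cleaves the aryl silyl ether without ester cleavage or Z/E isomerisation (desilylation).

**Compound list**

1 | (R)-(−)-carvone | CC1=CC[C@H](CC1=O)C(C)=C | starting material
2 | lithium (5R)-2-methyl-5-(prop-1-en-2-yl)cyclohex-1-en-1-olate | [Li+].CC1=C([O-])C[C@@H](CC1)C(C)=C | intermediate
3 | (5R)-2-methyl-5-(prop-1-en-2-yl)cyclohex-1-en-1-yl trifluoromethanesulfonate | CC1=C(OS(=O)(=O)C(F)(F)F)C[C@@H](CC1)C(C)=C | intermediate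
4 | (4R)-2-(1-ethoxyethenyl)-1-methyl-4-(prop-1-en-2-yl)cyclohex-1-ene | CC1=C(C(=C)OCC)C[C@@H](CC1)C(C)=C | intermediate
5 | (R)-4-benzyl-1,3-oxazolidin-2-one | O=C1N[C@H](Cc2ccccc2)CO1 | starting material
6 | lithium salt of (R)-4-benzyl-1,3-oxazolidin-2-one | [Li+].O=C1[N-][C@H](Cc2ccccc2)CO1 | intermediate
7 | (R)-3-acryloyl-4-benzyl-1,3-oxazolidin-2-one | C=CC(=O)N1[C@H](Cc2ccccc2)COC1=O | intermediate
8 | (R)-4-benzyl-3-[(4-ethoxy-15-noreudesma-4,11-dien-1α-yl)carbonyl]-1,3-oxazolidin-2-one | C=C(C)[C@@H]1CC[C@@]2(C)[C@@H](C(=O)N3[C@H](Cc4ccccc4)COC3=O)CCC(OCC)=C2C1 | intermediate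
9 | lithium 4-ethoxy-15-noreudesma-4,11-diene-1α-peroxycarboxylate | [Li+].C=C(C)[C@@H]1CC[C@@]2(C)[C@@H](C(=O)O[O-])CCC(OCC)=C2C1 | intermediate
10 | lithium 4-ethoxy-15-noreudesma-4,11-diene-1α-carboxylate | [Li+].C=C(C)[C@@H]1CC[C@@]2(C)[C@@H](C(=O)[O-])CCC(OCC)=C2C1 | intermediate
11 | 4-oxo-15-nor-5α-eudesm-11-ene-1α-carboxylic acid | C=C(C)[C@@H]1CC[C@@]2(C)[C@@H](C(=O)O)CCC(=O)[C@@H]2C1 | intermediate
12 | 2-thioxopyridin-1(2H)-yl 4-oxo-15-nor-5α-eudesm-11-ene-1α-carboxylate (Barton ester) | C=C(C)[C@@H]1CC[C@@]2(C)[C@@H](C(=O)ON3C=CC=CC3=S)CCC(=O)[C@@H]2C1 | intermediate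
13 | 15-nor-5α-eudesm-11-en-4-one (trans-fused; 7β-isopropenyl; 10β-methyl) | C=C(C)[C@@H]1CC[C@@]2(C)CCCC(=O)[C@@H]2C1 | intermediate
14 | potassium 15-nor-5α-eudesma-3,11-dien-4-olate | [K+].C=C(C)[C@@H]1CC[C@@]2(C)CCC=C([O-])[C@@H]2C1 | intermediate
15 | 15-nor-5α-eudesma-3,11-dien-4-yl trifluoromethanesulfonate | C=C(C)[C@@H]1CC[C@@]2(C)CCC=C(OS(=O)(=O)C(F)(F)F)[C@@H]2C1 | intermediate
16 | 5α-eudesma-3,11-dien-15-ol | C=C(C)[C@@H]1CC[C@@]2(C)CCC=C(CO)[C@@H]2C1 | intermediate
17 | 5α-eudesma-3,11-dien-15-yl [bis(2,2,2-trifluoroethoxy)phosphoryl]acetate | C=C(C)[C@@H]1CC[C@@]2(C)CCC=C(COC(=O)CP(=O)(OCC(F)(F)F)OCC(F)(F)F)[C@@H]2C1 | intermediate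
18 | 4-[(tert-butyldimethylsilyl)oxy]benzaldehyde | O=Cc1ccc(O[Si](C)(C)C(C)(C)C)cc1 | starting material
19 | potassium salt of the phosphonate carbanion of 17 | [K+].C=C(C)[C@@H]1CC[C@@]2(C)CCC=C(COC(=O)[CH-]P(=O)(OCC(F)(F)F)OCC(F)(F)F)[C@@H]2C1 | intermediate
20 | 5α-eudesma-3,11-dien-15-yl (Z)-3-[4-(tert-butyldimethylsilyloxy)phenyl]prop-2-enoate | C=C(C)[C@@H]1CC[C@@]2(C)CCC=C(COC(=O)/C=C\c3ccc(O[Si](C)(C)C(C)(C)C)cc3)[C@@H]2C1 | intermediate
21 | 12-hydroxy-5α-eudesma-3,11(13)-dien-15-yl (Z)-3-[4-(tert-butyldimethylsilyloxy)phenyl]prop-2-enoate | C=C(CO)[C@@H]1CC[C@@]2(C)CCC=C(COC(=O)/C=C\c3ccc(O[Si](C)(C)C(C)(C)C)cc3)[C@@H]2C1 | intermediate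
22 | 12-oxo-5α-eudesma-3,11(13)-dien-15-yl (Z)-3-[4-(tert-butyldimethylsilyloxy)phenyl]prop-2-enoate | C=C(C=O)[C@@H]1CC[C@@]2(C)CCC=C(COC(=O)/C=C\c3ccc(O[Si](C)(C)C(C)(C)C)cc3)[C@@H]2C1 | intermediate
23 | 15-[(Z)-3-(4-(tert-butyldimethylsilyloxy)phenyl)prop-2-enoyloxy]-5α-eudesma-3,11(13)-dien-12-oic acid | C=C(C(=O)O)[C@@H]1CC[C@@]2(C)CCC=C(COC(=O)/C=C\c3ccc(O[Si](C)(C)C(C)(C)C)cc3)[C@@H]2C1 | intermediate
24 | 2-[(2R,4aR,8aR)-8-({[(2Z)-3-(4-hydroxyphenyl)prop-2-enoyl]oxy}methyl)-4a-methyl-1,2,3,4,4a,5,6,8a-octahydronaphthalen-2-yl]prop-2-enoic acid | C=C(C(=O)O)[C@@H]1CC[C@@]2(C)CCC=C(COC(=O)/C=C\c3ccc(O)cc3)[C@@H]2C1 | target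

**Step count and risks**

Total step count: 13. Longest linear sequence: 12 (steps 1, 2 and 4–13; step 3 is the convergent preparation of the dienophile).

Steps most likely to fail:

1. Step 4 (key step). The first C3–C2 bond may form without closure onto the hindered, fully substituted C10, and the reagent-controlled facial selectivity works against the intrinsic preference of the diene, so the C10 epimer may form in quantity. Fallback, setting out from 1 and returning at 16: conjugate reduction of 1 (L-Selectride, then aqueous quench) should give (2R,5R)-dihydrocarvone F1. Condensation with (R)-1-phenylethylamine (toluene, Dean–Stark) gives imine F2. The d'Angelo Michael addition of its secondary enamine tautomer to ethyl vinyl ketone, then aqueous acetic acid, should give the diketone (2S,5R)-2-methyl-2-(3-oxopentyl)-5-(prop-1-en-2-yl)cyclohexan-1-one F3, with C10 set by the amine. Aldol condensation (NaOMe, MeOH) gives (+)-α-cyperone F4. Li/NH3 reduction with trapping of the enolate by PhNTf2 gives the 5α-configured enol triflate F5. Pd(OAc)2/PPh3 with HCO2H/Bu3N reduces it to α-selinene F6. SeO2/t-BuOOH should then oxidise the C15 methyl of the more nucleophilic trisubstituted double bond to give 16.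

2. Step 11. Chemoselectivity between the isopropenyl group and the ring double bond may be lost, and over-oxidation is possible. Fallback, setting out from 15 and returning at 24, with the allylic oxidation moved to the stage where the ring alkene is an electron-poor vinyl triflate: SeO2/t-BuOOH on 15 should give the C12 alcohol F7. TEMPO/PhI(OAc)2 gives the enal F8 and NaClO2 the acid F9. Esterification with 2-(trimethylsilyl)ethanol (DCC, DMAP) gives the 2-(trimethylsilyl)ethyl ester F10. Stille coupling with (tributylstannyl)methanol gives the allylic alcohol F11. Acylation with [bis(2,2,2-trifluoroethoxy)phosphoryl]acetic acid gives the phosphonoacetate F12. Still–Gennari olefination with 18 gives the protected (Z)-coumarate F13. TBAF then removes the aryl silyl ether and the 2-(trimethylsilyl)ethyl ester together to give 24.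

3. Step 8. Transmetalation of the hindered triflate may be slow, with competing protodestannylation or reduction of the triflate. Fallback, setting out from 15 and returning at 16: palladium-catalysed methoxycarbonylation (Pd(OAc)2, dppp, CO, MeOH, Et3N, DMF) should give methyl 5α-eudesma-3,11-dien-15-oate F14, which DIBAL-H (CH2Cl2, −78 °C) reduces to 16.

Further compounds
F1 | step 4 | (2R,5R)-2-methyl-5-(prop-1-en-2-yl)cyclohexan-1-one (dihydrocarvone) | C[C@@H]1CC[C@H](CC1=O)C(C)=C
F2 | step 4 | N-[(R)-1-phenylethyl]imine of dihydrocarvone | CC1CC[C@H](CC1=N[C@H](C)c2ccccc2)C(C)=C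
F3 | step 4 | (2S,5R)-2-methyl-2-(3-oxopentyl)-5-(prop-1-en-2-yl)cyclohexan-1-one | C=C(C)[C@@H]1CC[C@@](C)(CCC(=O)CC)C(=O)C1
F4 | step 4 | (+)-α-cyperone (eudesma-4,11-dien-3-one) | C=C(C)[C@@H]1CC[C@@]2(C)CCC(=O)C(C)=C2C1
F5 | step 4 | 5α-eudesma-3,11-dien-3-yl trifluoromethanesulfonate | C=C(C)[C@@H]1CC[C@@]2(C)CCC(OS(=O)(=O)C(F)(F)F)=C(C)[C@@H]2C1
F6 | step 4 | α-selinene (5α-eudesma-3,11-diene) | C=C(C)[C@@H]1CC[C@@]2(C)CCC=C(C)[C@@H]2C1
F7 | step 11 | 12-hydroxy-15-nor-5α-eudesma-3,11(13)-dien-4-yl trifluoromethanesulfonate | C=C(CO)[C@@H]1CC[C@@]2(C)CCC=C(OS(=O)(=O)C(F)(F)F)[C@@H]2C1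
F8 | step 11 | 12-oxo-15-nor-5α-eudesma-3,11(13)-dien-4-yl trifluoromethanesulfonate | C=C(C=O)[C@@H]1CC[C@@]2(C)CCC=C(OS(=O)(=O)C(F)(F)F)[C@@H]2C1
F9 | step 11 | 4-(trifluoromethanesulfonyloxy)-15-nor-5α-eudesma-3,11(13)-dien-12-oic acid | C=C(C(=O)O)[C@@H]1CC[C@@]2(C)CCC=C(OS(=O)(=O)C(F)(F)F)[C@@H]2C1
F10 | step 11 | 2-(trimethylsilyl)ethyl 4-(trifluoromethanesulfonyloxy)-15-nor-5α-eudesma-3,11(13)-dien-12-oate | C=C(C(=O)OCC[Si](C)(C)C)[C@@H]1CC[C@@]2(C)CCC=C(OS(=O)(=O)C(F)(F)F)[C@@H]2C1
F11 | step 11 | 2-(trimethylsilyl)ethyl 15-hydroxy-5α-eudesma-3,11(13)-dien-12-oate | C=C(C(=O)OCC[Si](C)(C)C)[C@@H]1CC[C@@]2(C)CCC=C(CO)[C@@H]2C1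
F12 | step 11 | 2-(trimethylsilyl)ethyl 15-{[bis(2,2,2-trifluoroethoxy)phosphoryl]acetoxy}-5α-eudesma-3,11(13)-dien-12-oate | C=C(C(=O)OCC[Si](C)(C)C)[C@@H]1CC[C@@]2(C)CCC=C(COC(=O)CP(=O)(OCC(F)(F)F)OCC(F)(F)F)[C@@H]2C1
F13 | step 11 | 2-(trimethylsilyl)ethyl 15-[(Z)-3-(4-(tert-butyldimethylsilyloxy)phenyl)prop-2-enoyloxy]-5α-eudesma-3,11(13)-dien-12-oate | C=C(C(=O)OCC[Si](C)(C)C)[C@@H]1CC[C@@]2(C)CCC=C(COC(=O)/C=C\c3ccc(O[Si](C)(C)C(C)(C)C)cc3)[C@@H]2C1
F14 | step 8 | methyl 5α-eudesma-3,11-dien-15-oate | C=C(C)[C@@H]1CC[C@@]2(C)CCC=C(C(=O)OC)[C@@H]2C1
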